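**The problem**

The target is an isoflavone: a 5,7-dihydroxychromen-4-one (benzo ring A fused to pyranone ring C) that carries a 2,3,4,6-tetramethoxyphenyl group (ring B) at C3; it has no stereocentre, so the task is one of connectivity and chemoselectivity. The most awkward bond is C3–C1', which joins the pyranone carbon next to the C4 carbonyl to an aryl carbon flanked by methoxy groups at C2' and C6', so that forming it late means a doubly ortho-hindered coupling of an electron-rich, easily protodemetalated ring B. Ring C has an unsubstituted C2 at the formyl oxidation level between O1 and C3; it opens at C2 under hard nucleophiles and is best made last, under mild conditions. Two free phenols on ring A (C5, C7) stand against four methyl ethers on ring B, which rules out a final global demethylation and calls for ring A protecting groups that leave under neutral conditions. Ring B is a 1,2,3,5-tetraoxygenated benzene with a free C5'–H between two methoxy groups and para-related methoxy groups at C3' and C6'; it is a strong carbon nucleophile and is easily oxidised to a quinone, so strongly electrophilic or oxidising late steps are unattractive. The feature that opens a different route is on ring A: O1 on C8a and the C4 acyl carbon on C4a are ortho neighbours, the C5 oxygen sits beside C4a and the C7 oxygen is meta to C8a. This is the pattern produced when an oxygen nucleophile and an acyl electrophile add across a 3,5-dialkoxybenzyne whose triple bond is C4a≡C8a. The remaining atoms, C2–C3–C4 with ring B on C3, are a three-carbon carboxylic acid (C4 the carboxyl carbon, C2 a masked formyl group), so ring C can be closed and joined to ring A in one operation.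

**Retrosynthesis**

Protecting groups (15 ⇒ 14). The two ring A hydroxyls are traced back to benzyl ethers in 14. Methyl ethers could not be told apart from those of ring B, and silyl ethers would not survive the fluoride of the key step. Benzyl ethers are inert to fluoride, organolithiums and base, and leave by hydrogenolysis, to which the methyl ethers are inert. The forward step must stop before the C2=C3 bond is reduced.

Aryne annulation (14 ⇒ 5 + 11, through aryne 12 and ketone 13). Three bonds are cut at once: C8a–O1, C4a–C4 and O1–C2. Cutting C3–C1' instead leaves the hindered coupling described above. Cutting only C4a–C4 (Friedel–Crafts logic) needs a second, electrophilic operation to insert C2 in the presence of the nucleophilic ring B. The chosen cut leaves two monocyclic benzene derivatives: acid 5, which already holds ring B, C2, C3 and C4, and the ortho-silylaryl triflate 11, which releases 3,5-bis(benzyloxy)benzyne 12. The forward reaction must add the carboxylate oxygen to C8a and not C4a, move the acyl group from that oxygen to C4a, and close ring C by displacement of the C2 methoxy group. The benzyloxy group beside the triple bond is what decides the first point.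

Acid 5 (5 ⇒ 4 ⇒ 3). The C2=C3 double bond is cut by a Wittig disconnection after tracing the acid back to its methyl ester 4. The ketone carbon of keto ester 3 becomes C3, its ester carbon becomes C4 and a methoxymethylene ylide supplies C2 with its leaving group. The neighbouring cut, Claisen formylation of an arylacetate, would need an extra reduction step to reach the arylacetate. The alkene geometry of 4 and 5 need not be controlled, since the key step erases it.

Keto ester 3 (3 ⇒ 1). The hindered C3–C1' bond is cut where C3 is still the ketone carbon of a small two-carbon electrophile. Compound 1 has only one kind of ring C–H, flanked by two methoxy groups, so lithiation is unambiguous and acylation by an oxalate diester gives 3. The most hindered bond of the target is thus made first, by a reaction that is indifferent to ortho substituents, and one step removes a cross-coupling from the plan.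

Aryne precursor (11 ⇒ 7 ⇒ 6). The C–Si bond is traced to an O-to-C silyl migration in the O-silyl ether of bromophenol 7, and the C–Br bond to ortho-bromination of commercial phenol 6. The bromine must enter between the hydroxyl and a benzyloxy group, which places the future silyl group on C4a and the triflate on C8a.

**Roads not taken**

Alternative 1: The most obvious cut is C3–C1' by Suzuki–Miyaura coupling of 5,7-bis(benzyloxy)-3-iodochromen-4-one A1 with (2,3,4,6-tetramethoxyphenyl)boronic acid A2, using a zerovalent palladium catalyst such as Pd(PPh3)4. The coupling forms the one bond that is doubly ortho-substituted on the boron partner. A2 is a 2,6-dialkoxyarylboronic acid, a class that protodeboronates quickly in aqueous base, and its transmetalation is slow for the same steric reason. A1 has a base-sensitive C2 and needs about three steps of its own from a protected ring A ketone. The step count is no lower, and the key step makes one bond where the chosen plan makes three and avoids the hindered coupling altogether.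

Alternative 2: The classical deoxybenzoin route cuts C4–C4a and then C2. Houben–Hoesch acylation of phloroglucinol with 2-(2,3,4,6-tetramethoxyphenyl)acetonitrile A3 gives 1-(2,4,6-trihydroxyphenyl)-2-(2,3,4,6-tetramethoxyphenyl)ethan-1-one A4, and A4 is closed with a formamide-derived one-carbon electrophile. The route is short and needs no protecting groups; in step count it is not inferior to the chosen plan, although A3 must itself be made from 1 by a one-carbon homologation. Its weakness is mechanistic: both bond-forming steps are electrophilic substitutions in strong Lewis acid, and ring B of A3 and A4 is itself a first-rate nucleophile at C5'. Ring B can compete with ring A for the acylium or nitrilium ion and with the benzylic carbon of A4 for the iminium electrophile. The rings are assembled in separate operations, and it is the route most chemists would draw first. The chosen plan joins the rings under fluoride in an aprotic medium, where ring B is a spectator. The classical route is kept as the fallback for the key step.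

Alternative 3: The biomimetic cut is a 1,2-shift of ring B from C2 to C3. Claisen–Schmidt condensation of 2,3,4,6-tetramethoxybenzaldehyde A5 with 1-[2,4-bis(benzyloxy)-6-hydroxyphenyl]ethan-1-one A6 gives the chalcone (E)-1-[2,4-bis(benzyloxy)-6-hydroxyphenyl]-3-(2,3,4,6-tetramethoxyphenyl)prop-2-en-1-one A7. Oxidative rearrangement of A7 with Tl(NO3)3 (trivalent thallium) or PhI(OAc)2 in methanol gives the racemic acetal 1-[2,4-bis(benzyloxy)-6-hydroxyphenyl]-3,3-dimethoxy-2-(2,3,4,6-tetramethoxyphenyl)propan-1-one A8, and A8 closes to 14 in acid. The migrating ring is electron-rich, which favours the shift, but the oxidant meets a ring B whose para-related C3' and C6' methoxy groups invite oxidative demethylation to a quinone. The free ortho hydroxyl of A7 competes by cyclisation to an aurone or a flavone, so it needs an extra protecting step. The condensation uses the doubly ortho-substituted aldehyde A5, and a stoichiometric toxic metal or a further oxidant is required. The chosen plan uses no oxidant at any stage.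

Key step: step 6

Remark: 1 and 6 are taken as purchasable (1 is otherwise one O-methylation from 3,4,5-trimethoxyphenol); compounds 4, 5 and 13 are drawn as E isomers, and any Z isomer from step 2 is carried through, because step 6 destroys the alkene geometry.

**Route**

Step 1
Reactants: 1 1,2,3,5-tetramethoxybenzene
Product: 3 methyl 2-oxo-2-(2,3,4,6-tetramethoxyphenyl)acetate, via (2,3,4,6-tetramethoxyphenyl)lithium 2 (not isolated)
Conditions: n-BuLi, TMEDA, THF, 0 °C; then added to (CO2Me)2 (3 equiv), THF, –78 °C; aq. NH4Cl
Reagents that add atoms: dimethyl oxalate, COC(=O)C(=O)OC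
Why: Directed ortho-metalation; both free ring positions of 1 are equivalent and each lies between two methoxy groups, so the site of lithiation is unambiguous. Inverse addition of 2 to excess oxalate diester at low temperature stops at the keto ester because the tetrahedral adduct persists until the quench.

Step 2
Reactants: 3 methyl 2-oxo-2-(2,3,4,6-tetramethoxyphenyl)acetate
Product: 4 methyl (E)-3-methoxy-2-(2,3,4,6-tetramethoxyphenyl)prop-2-enoate
Conditions: Ph3P(CH2OMe)Cl, KOtBu, THF, 0 °C to rt
Reagents that add atoms: (methoxymethyl)triphenylphosphonium chloride, COC[P+](c1ccccc1)(c1ccccc1)c1ccccc1.[Cl-]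
Why: Wittig methoxymethylenation of an α-keto ester, the standard entry to β-methoxyacrylates. The two ortho methoxy groups twist ring B out of conjugation, which keeps the ketone electrophilic, and the E/Z outcome does not matter for step 6.

Step 3
Reactants: 4 methyl (E)-3-methoxy-2-(2,3,4,6-tetramethoxyphenyl)prop-2-enoate
Product: 5 (E)-3-methoxy-2-(2,3,4,6-tetramethoxyphenyl)prop-2-enoic acid
Conditions: LiOH, THF/MeOH/H2O, 50 °C; then 1 M HCl to pH 3, 0 °C
Reagents that add atoms: lithium hydroxide, [Li+].[OH-]
Why: Ester saponification by acyl–oxygen cleavage; the hindered, vinylogous carbonate ester needs gentle heating. The β-methoxy enol ether tolerates hydroxide, and brief cold acidification frees the acid without hydrolysing the enol ether.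

Step 4
Reactants: 6 3,5-bis(benzyloxy)phenol
Product: 7 3,5-bis(benzyloxy)-2-bromophenol
Conditions: NBS (1.0 equiv), CH2Cl2, –78 to –40 °C
Reagents that add atoms: N-bromosuccinimide, O=C1CCC(=O)N1Br
Why: Electrophilic aromatic bromination; one equivalent of NBS in a non-polar solvent at low temperature should brominate ortho to the free hydroxyl (two equivalent sites, hydrogen-bond delivery by the phenol) and not at C4, which is shielded by two benzyloxy groups.

Step 5
Reactants: 7 3,5-bis(benzyloxy)-2-bromophenol
Product: 11 3,5-bis(benzyloxy)-2-(trimethylsilyl)phenyl trifluoromethanesulfonate, via aryl trimethylsilyl ether 8 (not isolated), via ortho-lithiated silyl ether 9 (not isolated), via lithium silylphenoxide 10 (not isolated)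
Conditions: HMDS, THF, 65 °C, then evaporate; n-BuLi, THF, –100 to –78 °C; Tf2O, –100 °C to rt
Reagents that add atoms: hexamethyldisilazane, C[Si](C)(C)N[Si](C)(C)C; trifluoromethanesulfonic anhydride, O=S(=O)(OS(=O)(=O)C(F)(F)F)C(F)(F)F
Why: O-silylation, then bromine–lithium exchange (faster at –100 °C than benzylic deprotonation) triggers a 1,3 O-to-C silyl shift (retro-Brook rearrangement) driven by phenoxide formation. Triflation of 10 in the same flask gives the ortho-silylaryl triflate; this is the standard preparation of fluoride-triggered aryne precursors from ortho-bromophenols.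

Step 6
Reactants: 5 (E)-3-methoxy-2-(2,3,4,6-tetramethoxyphenyl)prop-2-enoic acid; 11 3,5-bis(benzyloxy)-2-(trimethylsilyl)phenyl trifluoromethanesulfonate
Product: 14 5,7-bis(benzyloxy)-3-(2,3,4,6-tetramethoxyphenyl)-4H-chromen-4-one, via 3,5-bis(benzyloxy)benzyne 12 (not isolated), via ortho-hydroxyaryl enone 13 (not isolated)
Conditions: 5 (1.0 equiv), 11 (1.5 equiv), CsF (4 equiv), THF, 125 °C, sealed tube
Reagents that add atoms: none
Why: Proposed new method: fluoride removes the silyl group of 11 and triflate leaves, giving aryne 12 with its triple bond between the future C4a and C8a; the caesium carboxylate of 5 adds through oxygen to C8a, the aryne carbon remote from the C5 benzyloxy group, because that more linear, distorted terminus is the more electrophilic one and the carbanion developing at C4a is stabilised inductively by the adjacent C5–O bond. The C4a carbanion then attacks the ester carbonyl on the neighbouring oxygen (4-exo-trig, through a benzoxetene alkoxide) and ring opening moves the acyl group from O to C, giving phenoxide 13 (an anionic ortho-Fries-type shift, in sum insertion of the aryne into the C–O bond of the acid). The C8a phenoxide of 13 closes ring C by 6-endo-trig conjugate addition to the methoxy-bearing carbon (the future C2), and the resulting enolate expels methoxide (E1cB), which gives the pyranone and removes the alkene geometry from the problem. The closest known reaction type is the CsF-mediated insertion of arynes from ortho-silylaryl triflates into the C–O bond of carboxylic acids to give ortho-hydroxyaryl ketones, which with unsaturated acids continue in the same flask by conjugate ring closure to chroman-4-ones and flavones; the related annulation of such arynes with salicylates gives xanthones. New here are the β-alkoxyacrylic acid, whose leaving group turns the closing conjugate addition into an addition–elimination that delivers the chromone oxidation level directly, and its less electrophilic, vinylogous carbonate carbonyl. No stereocentre is formed. The step needs two selectivities: the regiochemistry of addition to 12, secured by the C5 benzyloxy group beside the triple bond (the C7 benzyloxy group, meta to C8a, has only a minor influence), and acyl transfer in preference to protonation of the C4a carbanion or its conjugate attack on the acrylate β-carbon, which the aprotic medium, the proximity of the carbonyl in the twisted aryl ester and the donor-substituted, poorly electrophilic β-carbon should favour.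

Step 7
Reactants: 14 5,7-bis(benzyloxy)-3-(2,3,4,6-tetramethoxyphenyl)-4H-chromen-4-one
Product: 15 5,7-dihydroxy-3-(2,3,4,6-tetramethoxyphenyl)-4H-chromen-4-one
Conditions: H2 (1 atm), palladium on carbon (Pd/C), EtOAc/MeOH, rt
Reagents that add atoms: none
Why: Hydrogenolysis of the two benzyl aryl ethers; the methyl ethers are inert. The C2=C3 bond, part of a vinylogous ester and shielded by ring B, is reduced more slowly than the O-benzyl bonds are cleaved, so the reaction is stopped after uptake of two equivalents of H2.

**Compound list**

1 | 1,2,3,5-tetramethoxybenzene | COc1cc(OC)c(OC)c(OC)c1 | starting material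
2 | (2,3,4,6-tetramethoxyphenyl)lithium | [Li]c1c(OC)cc(OC)c(OC)c1OC | intermediate
3 | methyl 2-oxo-2-(2,3,4,6-tetramethoxyphenyl)acetate | COC(=O)C(=O)c1c(OC)cc(OC)c(OC)c1OC | intermediate
4 | methyl (E)-3-methoxy-2-(2,3,4,6-tetramethoxyphenyl)prop-2-enoate | CO/C=C(/C(=O)OC)c1c(OC)cc(OC)c(OC)c1OC | intermediate
5 | (E)-3-methoxy-2-(2,3,4,6-tetramethoxyphenyl)prop-2-enoic acid | CO/C=C(/C(=O)O)c1c(OC)cc(OC)c(OC)c1OC | intermediate
6 | 3,5-bis(benzyloxy)phenol | Oc1cc(OCc2ccccc2)cc(OCc2ccccc2)c1 | starting material
7 | 3,5-bis(benzyloxy)-2-bromophenol | Oc1cc(OCc2ccccc2)cc(OCc2ccccc2)c1Br | intermediate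
8 | [3,5-bis(benzyloxy)-2-bromophenoxy]trimethylsilane | C[Si](C)(C)Oc1cc(OCc2ccccc2)cc(OCc2ccccc2)c1Br | intermediate
9 | [2,4-bis(benzyloxy)-6-(trimethylsilyloxy)phenyl]lithium | C[Si](C)(C)Oc1cc(OCc2ccccc2)cc(OCc2ccccc2)c1[Li] | intermediate
10 | lithium 3,5-bis(benzyloxy)-2-(trimethylsilyl)phenoxide | [Li+].[O-]c1cc(OCc2ccccc2)cc(OCc2ccccc2)c1[Si](C)(C)C | intermediate
11 | 3,5-bis(benzyloxy)-2-(trimethylsilyl)phenyl trifluoromethanesulfonate | C[Si](C)(C)c1c(OCc2ccccc2)cc(OCc2ccccc2)cc1OS(=O)(=O)C(F)(F)F | intermediate
12 | 3,5-bis(benzyloxy)benzyne (triple bond between the carbons that become C4a and C8a) | C1#CC(OCc2ccccc2)=CC(OCc2ccccc2)=C1 | intermediate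
13 | (E)-1-[2,4-bis(benzyloxy)-6-hydroxyphenyl]-3-methoxy-2-(2,3,4,6-tetramethoxyphenyl)prop-2-en-1-one (present as its caesium phenoxide) | CO/C=C(/C(=O)c1c(O)cc(OCc2ccccc2)cc1OCc1ccccc1)c1c(OC)cc(OC)c(OC)c1OC | intermediate
14 | 5,7-bis(benzyloxy)-3-(2,3,4,6-tetramethoxyphenyl)-4H-chromen-4-one | COc1cc(OC)c(-c2coc3cc(OCc4ccccc4)cc(OCc4ccccc4)c3c2=O)c(OC)c1OC | intermediate
15 | 5,7-dihydroxy-3-(2,3,4,6-tetramethoxyphenyl)-4H-chromen-4-one | COc1cc(OC)c(-c2coc3cc(O)cc(O)c3c2=O)c(OC)c1OC | target

**Step count and risks**

Total step count: 7. Longest linear sequence: 5 steps (steps 1, 2, 3, 6, 7); the aryne precursor branch is 2 steps (steps 4, 5).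

Step 6 (key step, proposed new method). The sequence may stop at O-arylation of the carboxylate if the C4a carbanion is protonated, by the acid proton held as bifluoride or by traces of water, before the O-to-C acyl shift. The carbanion may also attack the acrylate β-carbon in place of the carbonyl, the aryne may be consumed by the methoxide or methanol released on ring closure, and ring closure of 13 may be incomplete. The cause is that the β-methoxyacrylate carbonyl is a vinylogous carbonate and a weaker electrophile than the carbonyls of the known insertions, and the carbanion is crowded by the C5 benzyloxy group. The fallback uses known chemistry and no aryne; it sets out from 3 and comes back to the route at 15. Wolff–Kishner reduction of 3 (N2H4·H2O, KOH, ethylene glycol, heating; then HCl), with ester hydrolysis under the same conditions, should give 2-(2,3,4,6-tetramethoxyphenyl)acetic acid F1. Friedel–Crafts acylation of phloroglucinol with F1 in BF3·OEt2 should give 1-(2,4,6-trihydroxyphenyl)-2-(2,3,4,6-tetramethoxyphenyl)ethan-1-one F2, the same ketone that Alternative 2 reaches as A4. Formylative ring closure of F2 (DMF, BF3·OEt2, MsCl) should give 15 directly, with the liabilities named under Alternative 2 accepted.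

Step 2. Olefination may be slow or incomplete because the ketone is shielded by two ortho methoxy groups, and the ylide or alkoxide may attack the ester instead. The fallback sets out from 3 and comes back at 4. Ionic hydrogenation of the electron-rich aryl ketone of 3 (Et3SiH, TFA) should give methyl 2-(2,3,4,6-tetramethoxyphenyl)acetate F3. Claisen formylation of F3 (HCO2Me, NaH, THF) should give methyl (Z)-3-hydroxy-2-(2,3,4,6-tetramethoxyphenyl)prop-2-enoate F4, the hydrogen-bonded enol of the formyl ester. O-Methylation of F4 (Me2SO4, K2CO3, acetone) should give 4.

Step 4. Bromination may go para to the hydroxyl (C4) or twice, since all three free positions of 6 are activated. The fallback sets out from 6 and comes back at 11, bypassing 7 and the low-temperature lithiation of step 5. Carbamoylation of 6 (i-PrNCO, Et3N) should give 3,5-bis(benzyloxy)phenyl N-(propan-2-yl)carbamate F5. In situ N-silylation of F5 (TMSOTf, TMEDA), directed ortho-lithiation between the carbamate and a benzyloxy group (n-BuLi, TMEDA, Et2O, –78 °C) and quenching with TMSCl should give 3,5-bis(benzyloxy)-2-(trimethylsilyl)phenyl N-(propan-2-yl)carbamate F6. Carbamate cleavage of F6 (DBU, Et2NH, MeCN, 40 °C) should free 3,5-bis(benzyloxy)-2-(trimethylsilyl)phenol F7, and PhNTf2 should convert F7 in the same flask into 11.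

Step 7. The C2=C3 bond may be over-reduced to the isoflavanone, or cleavage of the C5 benzyl ether may stall. The fallback sets out from 14 and comes back at 15 with no new compound. It is a Lewis-acid debenzylation with BCl3 and pentamethylbenzene as cation scavenger in CH2Cl2 at –78 °C. This mechanism cannot touch the enone double bond, and at that temperature it should leave the ring B methyl ethers, none of which is ortho to a carbonyl, intact.

**Further compounds**

F1 | step 6 | 2-(2,3,4,6-tetramethoxyphenyl)acetic acid | OC(=O)Cc1c(OC)cc(OC)c(OC)c1OC
F2 | step 6 | 1-(2,4,6-trihydroxyphenyl)-2-(2,3,4,6-tetramethoxyphenyl)ethan-1-one | O=C(Cc1c(OC)cc(OC)c(OC)c1OC)c1c(O)cc(O)cc1O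
F3 | step 2 | methyl 2-(2,3,4,6-tetramethoxyphenyl)acetate | COC(=O)Cc1c(OC)cc(OC)c(OC)c1OC
F4 | step 2 | methyl (Z)-3-hydroxy-2-(2,3,4,6-tetramethoxyphenyl)prop-2-enoate | O/C=C(\C(=O)OC)c1c(OC)cc(OC)c(OC)c1OC
F5 | step 4 | 3,5-bis(benzyloxy)phenyl N-(propan-2-yl)carbamate | CC(C)NC(=O)Oc1cc(OCc2ccccc2)cc(OCc2ccccc2)c1
F6 | step 4 | 3,5-bis(benzyloxy)-2-(trimethylsilyl)phenyl N-(propan-2-yl)carbamate | CC(C)NC(=O)Oc1cc(OCc2ccccc2)cc(OCc2ccccc2)c1[Si](C)(C)C
F7 | step 4 | 3,5-bis(benzyloxy)-2-(trimethylsilyl)phenol | Oc1cc(OCc2ccccc2)cc(OCc2ccccc2)c1[Si](C)(C)C
F0 | step 7 | none | none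
A1 | alternative 1 | 5,7-bis(benzyloxy)-3-iodo-4H-chromen-4-one | O=c1c(I)coc2cc(OCc3ccccc3)cc(OCc3ccccc3)c12
A2 | alternative 1 | (2,3,4,6-tetramethoxyphenyl)boronic acid | COc1cc(OC)c(B(O)O)c(OC)c1OC
A3 | alternative 2 | 2-(2,3,4,6-tetramethoxyphenyl)acetonitrile | N#CCc1c(OC)cc(OC)c(OC)c1OC
A4 | alternative 2 | 1-(2,4,6-trihydroxyphenyl)-2-(2,3,4,6-tetramethoxyphenyl)ethan-1-one | O=C(Cc1c(OC)cc(OC)c(OC)c1OC)c1c(O)cc(O)cc1O
A5 | alternative 3 | 2,3,4,6-tetramethoxybenzaldehyde | COc1cc(OC)c(C=O)c(OC)c1OC
A6 | alternative 3 | 1-[2,4-bis(benzyloxy)-6-hydroxyphenyl]ethan-1-one | CC(=O)c1c(O)cc(OCc2ccccc2)cc1OCc1ccccc1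
A7 | alternative 3 | (E)-1-[2,4-bis(benzyloxy)-6-hydroxyphenyl]-3-(2,3,4,6-tetramethoxyphenyl)prop-2-en-1-one | COc1cc(OC)c(/C=C/C(=O)c2c(O)cc(OCc3ccccc3)cc2OCc2ccccc2)c(OC)c1OC
A8 | alternative 3 | 1-[2,4-bis(benzyloxy)-6-hydroxyphenyl]-3,3-dimethoxy-2-(2,3,4,6-tetramethoxyphenyl)propan-1-one (racemic) | COC(OC)C(C(=O)c1c(O)cc(OCc2ccccc2)cc1OCc1ccccc1)c1c(OC)cc(OC)c(OC)c1OC
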